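The flavone is disconnected at C3–C4. C4 is a carbonyl carbon on ring A, whose 2,4,6-trioxygenation is symmetric, and C2–C3 is an alkyne-level two-carbon unit on ring B. An acyl Sonogashira coupling of 2,4,6-trimethoxybenzoyl chloride with the benzyl-protected ring B arylacetylene therefore delivers, in one operation, a diaryl ynone with the whole carbon skeleton in place. Because the two ortho methoxy groups of ring A are equivalent, either oxygen can become O1 in the subsequent ICl-induced demethylative 6-endo closure of ring C. One hydrogenolysis then removes the C3 iodine and the benzyl group on O4'.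

Key step: step 6

Assumption: in step 7 the O-methyl group of the cyclised oxonium ion is taken to leave as chloromethane, because chloride is the only nucleophilic counter-ion that ICl supplies.

Step 1
Reactants: 1 2,5-dimethoxybenzaldehyde
Product: 3 2,5-dimethoxyphenol, via 2,5-dimethoxyphenyl formate 2 (not isolated)
Conditions: mCPBA, CH2Cl2, 0 °C to rt; aq NaHCO3 wash; then K2CO3 (cat.), MeOH, rt
Reagents that add atoms: mCPBA, OOC(=O)c1cccc(Cl)c1
Why: Baeyer–Villiger (Dakin-type) oxidation, in which the electron-rich aryl group bearing an ortho methoxy group migrates in preference to hydride, followed by base-catalysed methanolysis of the aryl formate, should give the phenol.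

Step 2
Reactants: 3 2,5-dimethoxyphenol
Product: 4 2-(benzyloxy)-1,4-dimethoxybenzene
Conditions: BnBr, K2CO3, DMF, rt
Reagents that add atoms: benzyl bromide, BrCc1ccccc1
Why: Williamson ether synthesis, the phenoxide being the only nucleophile present for SN2 attack on benzyl bromide.

Step 3
Reactants: 4 2-(benzyloxy)-1,4-dimethoxybenzene
Product: 6 4-(benzyloxy)-2,5-dimethoxybenzaldehyde, via aryl iminium chloride 5 (not isolated)
Conditions: POCl3, DMF, 0 to 70 °C; then ice-water
Reagents that add atoms: N,N-dimethylformamide, CN(C)C=O; water, O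
Why: Vilsmeier–Haack formylation should occur at the unhindered carbon para to the benzyloxy group and ortho to a methoxy group, the same position at which 1,2,4-trialkoxybenzenes are formylated, and hydrolysis of the iminium salt releases the aldehyde.

Step 4
Reactants: 6 4-(benzyloxy)-2,5-dimethoxybenzaldehyde; 7 dimethyl (1-diazo-2-oxopropyl)phosphonate
Product: 8 1-(benzyloxy)-4-ethynyl-2,5-dimethoxybenzene
Conditions: K2CO3, MeOH/THF, rt
Reagents that add atoms: dimethyl (1-diazo-2-oxopropyl)phosphonate (7), COP(=O)(OC)C(=[N+]=[N-])C(C)=O
Why: Ohira–Bestmann variant of the Seyferth–Gilbert homologation, in which methoxide deacetylates 7, the diazophosphonate anion olefinates the aldehyde, and the diazoalkene loses N2 with a 1,2-hydrogen shift to give the terminal alkyne under conditions that leave the benzyl ether untouched.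

Step 5
Reactants: 9 2,4,6-trimethoxybenzoic acid
Product: 10 2,4,6-trimethoxybenzoyl chloride
Conditions: (COCl)2, DMF (cat.), CH2Cl2, 0 °C to rt; evaporate, use crude at once
Reagents that add atoms: oxalyl chloride, O=C(Cl)C(Cl)=O
Why: Acid chloride formation through the catalytic chloroiminium species should be fast at low temperature, which limits protodecarboxylation of the electron-rich acid, and all by-products are gases.

Step 6
Reactants: 10 2,4,6-trimethoxybenzoyl chloride; 8 1-(benzyloxy)-4-ethynyl-2,5-dimethoxybenzene
Product: 11 3-[4-(benzyloxy)-2,5-dimethoxyphenyl]-1-(2,4,6-trimethoxyphenyl)prop-2-yn-1-one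
Conditions: PdCl2(PPh3)2 (2 mol %), CuI (4 mol %), Et3N (1.5 equiv), THF, rt, Ar
Reagents that add atoms: none
Why: The divalent palladium precatalyst is reduced in the flask to zerovalent palladium, which inserts into the carbon–chlorine bond of 10; the copper acetylide formed from 8, CuI and Et3N transmetalates, and reductive elimination forms C3–C4 to release ynone 11. This is a standard acyl Sonogashira coupling of an aroyl chloride with a terminal arylacetylene. No ring is closed and no stereocentre is created. The selectivity needed is cross-coupling over oxidative alkyne dimerisation and over decarbonylation of the acyl palladium species; exclusion of oxygen, a slight excess of 10 and room temperature should secure it, and 10 has no α-hydrogen, so Et3N cannot convert it into a ketene. The two ortho methoxy groups slow oxidative addition but also shield the carbonyl group from amine attack, so a longer reaction time is preferable to heating.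

Step 7
Reactants: 11 3-[4-(benzyloxy)-2,5-dimethoxyphenyl]-1-(2,4,6-trimethoxyphenyl)prop-2-yn-1-one
Product: 13 2-[4-(benzyloxy)-2,5-dimethoxyphenyl]-3-iodo-5,7-dimethoxy-4H-chromen-4-one, via 1-methylchromen-1-ium chloride 12 (not isolated)
Conditions: ICl (1.2 equiv), CH2Cl2, −78 °C; then aq Na2S2O3
Reagents that add atoms: iodine monochloride, ClI
Why: Electrophilic iodocyclisation of a 2-methoxyaryl ynone to a 3-iodochromone, in which the iodonium ion across C2–C3 is opened at C2 (the carbon whose positive charge the alkoxy-rich ring B stabilises) by one of the two equivalent ortho methoxy oxygens of ring A in a 6-endo-dig closure of ring C, after which chloride removes the methyl group from oxonium ion 12 by SN2 attack.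

Step 8
Reactants: 13 2-[4-(benzyloxy)-2,5-dimethoxyphenyl]-3-iodo-5,7-dimethoxy-4H-chromen-4-one
Product: 14 2-(4-hydroxy-2,5-dimethoxyphenyl)-5,7-dimethoxy-4H-chromen-4-one
Conditions: H2 (1 atm), 10% Pd/C, NaOAc, EtOAc/MeOH, rt
Reagents that add atoms: none
Why: Heterogeneous palladium-catalysed hydrogenolysis should cleave the carbon–iodine bond (hydrodehalogenation, with NaOAc taking up the HI) and the benzylic carbon–oxygen bond in the same operation, while the vinylogous-ester C2=C3 bond of the chromone is reduced far more slowly, so the reaction is stopped once both groups are gone.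

Compound list
1 | 2,5-dimethoxybenzaldehyde | COc1ccc(OC)c(C=O)c1 | starting material
2 | 2,5-dimethoxyphenyl formate | COc1ccc(OC)c(OC=O)c1 | intermediate
3 | 2,5-dimethoxyphenol | COc1ccc(OC)c(O)c1 | intermediate
4 | 2-(benzyloxy)-1,4-dimethoxybenzene | COc1ccc(OC)c(OCc2ccccc2)c1 | intermediate
5 | N-{[4-(benzyloxy)-2,5-dimethoxyphenyl]methylidene}-N-methylmethanaminium chloride | C[N+](C)=Cc1cc(OC)c(OCc2ccccc2)cc1OC.[Cl-] | intermediate
6 | 4-(benzyloxy)-2,5-dimethoxybenzaldehyde | O=Cc1cc(OC)c(OCc2ccccc2)cc1OC | intermediate
7 | dimethyl (1-diazo-2-oxopropyl)phosphonate | COP(=O)(OC)C(=[N+]=[N-])C(C)=O | starting material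
8 | 1-(benzyloxy)-4-ethynyl-2,5-dimethoxybenzene | C#Cc1cc(OC)c(OCc2ccccc2)cc1OC | intermediate
9 | 2,4,6-trimethoxybenzoic acid | COc1cc(OC)c(C(=O)O)c(OC)c1 | starting material
10 | 2,4,6-trimethoxybenzoyl chloride | COc1cc(OC)c(C(Cl)=O)c(OC)c1 | intermediate
11 | 3-[4-(benzyloxy)-2,5-dimethoxyphenyl]-1-(2,4,6-trimethoxyphenyl)prop-2-yn-1-one | COc1cc(OC)c(C(=O)C#Cc2cc(OC)c(OCc3ccccc3)cc2OC)c(OC)c1 | intermediate
12 | 2-[4-(benzyloxy)-2,5-dimethoxyphenyl]-3-iodo-5,7-dimethoxy-1-methyl-4-oxo-4H-chromen-1-ium chloride | C[O+]1c2cc(OC)cc(OC)c2C(=O)C(I)=C1c3cc(OC)c(OCc4ccccc4)cc3OC.[Cl-] | intermediate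
13 | 2-[4-(benzyloxy)-2,5-dimethoxyphenyl]-3-iodo-5,7-dimethoxy-4H-chromen-4-one | COc1cc(OC)c2c(=O)c(I)c(-c3cc(OC)c(OCc4ccccc4)cc3OC)oc2c1 | intermediate
14 | 2-(4-hydroxy-2,5-dimethoxyphenyl)-5,7-dimethoxy-4H-chromen-4-one | COc1cc(OC)c2c(=O)cc(-c3cc(OC)c(O)cc3OC)oc2c1 | target

Total step count: 8 steps.
Longest linear sequence: 7 steps (steps 1, 2, 3, 4, 6, 7 and 8; step 5 is the one-step side branch).

Steps most likely to fail

Step 6. Oxidative addition into the doubly ortho-substituted, electron-rich aroyl chloride may be slow, so that hydrolysis of the acid chloride or copper-mediated dimerisation of the alkyne outruns the cross-coupling. The fallback sets out from 8 and forms the same C3–C4 bond by carbonyl addition. Deprotonation of 8 with n-BuLi in THF at −78 °C should give the lithium acetylide of 8, F1. Addition of purchased 2,4,6-trimethoxybenzaldehyde and a mild aqueous NH4Cl quench should give racemic 3-[4-(benzyloxy)-2,5-dimethoxyphenyl]-1-(2,4,6-trimethoxyphenyl)prop-2-yn-1-ol, F2, which is acid-sensitive and is kept neutral. Oxidation of this doubly activated carbinol with MnO2 in CH2Cl2 at rt returns to the route at 11.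

Step 7. Electrophilic iodination of the two alkoxy-rich arenes may compete with activation of the alkyne and consume the ICl, or demethylation of the oxonium ion may be incomplete. The fallback sets out from 11 and avoids iodine. BCl3 with pentamethylbenzene in CH2Cl2 at −78 to 0 °C should remove one carbonyl-chelated ortho methyl group of ring A and the benzyl group, giving 1-(2-hydroxy-4,6-dimethoxyphenyl)-3-(4-hydroxy-2,5-dimethoxyphenyl)prop-2-yn-1-one, F3. A catalytic amount of TfOH in CH2Cl2 should then close ring C by 6-endo oxa-Michael addition of the ring A phenol to the ynone. Any β-chloro enone formed by HCl addition would converge on the same product by addition–elimination. This fallback rejoins the route at 14, so step 8 is not needed.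

Step 8. The chromone C2=C3 bond may be reduced further to the flavanone, or iodide may poison the catalyst surface so that cleavage of the carbon–iodine or benzyl bond stalls. The fallback sets out from 13 and separates the two cleavages without hydrogen gas. Homogeneous formate reduction of the vinyl iodide with Pd(PPh3)4 and HCO2Na in DMF at 80 °C should give 2-[4-(benzyloxy)-2,5-dimethoxyphenyl]-5,7-dimethoxy-4H-chromen-4-one, F4. Acidolysis of its benzyl ether with TFA and pentamethylbenzene as cation scavenger at rt then returns to the route at 14.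

Further compounds
F1 | step 6 | lithium acetylide of 8, lithium [4-(benzyloxy)-2,5-dimethoxyphenyl]ethynide | [Li]C#Cc1cc(OC)c(OCc2ccccc2)cc1OC
F2 | step 6 | rac-3-[4-(benzyloxy)-2,5-dimethoxyphenyl]-1-(2,4,6-trimethoxyphenyl)prop-2-yn-1-ol | COc1cc(OC)c(C(O)C#Cc2cc(OC)c(OCc3ccccc3)cc2OC)c(OC)c1
F3 | step 7 | 1-(2-hydroxy-4,6-dimethoxyphenyl)-3-(4-hydroxy-2,5-dimethoxyphenyl)prop-2-yn-1-one | COc1cc(O)c(C(=O)C#Cc2cc(OC)c(O)cc2OC)c(OC)c1
F4 | step 8 | 2-[4-(benzyloxy)-2,5-dimethoxyphenyl]-5,7-dimethoxy-4H-chromen-4-one | COc1cc(OC)c2c(=O)cc(-c3cc(OC)c(OCc4ccccc4)cc3OC)oc2c1
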